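**Retrosynthetic overview**

1. The strategy rests on the O2–C3 bond of the five-membered lactone (ring B) of the 5,7-dimethoxy-2-benzofuran-1(3H)-one. C3 is a benzylic carbon that sits, on benzene ring A, ortho to the carbon carrying the carboxyl carbon C1, so ring B is the lactone of a benzylic alcohol and C3 can be carried as the plain ArCH2 of an open-chain methyl 2-alkyl-4,6-dimethoxybenzoate.
2. Last disconnection: C3–O2, made by enzymatic hydroxylation of that benzylic CH2 with the whole side chain (remote acetate, methyl ketone) already in place; the new hydroxyl then closes ring B onto the ester.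
3. Aryl–CH2 bond: B-alkyl Suzuki coupling of methyl 2-bromo-4,6-dimethoxybenzoate with the 9-BBN adduct of a terminal alkene.
4. Chain: copper-catalysed opening of an (S)-oxirane (from hydrolytic kinetic resolution) by non-8-enylmagnesium bromide sets the remote (R)-carbinol; the methyl ketone travels as a dioxolane until the step before the last.
5. Ring order: ring A is bought; ring B is closed last.

Key step: step 11

Remark: salen is N,N'-bis(3,5-di-tert-butylsalicylidene)-1,2-cyclohexanediaminate; the (S,S) cobalt complex is taken to hydrolyse the (R)-oxirane faster, as it does with simple monoalkyl oxiranes, and the P450 variant of step 11 is to be chosen by screening.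

**Route**

Step 1
Reactants: 1 hex-5-en-2-one
Product: 2 2-(but-3-en-1-yl)-2-methyl-1,3-dioxolane
Conditions: ethylene glycol, p-TsOH·H2O (cat.), toluene, reflux, Dean–Stark
Reagents that add atoms: ethylene glycol, OCCO
Why: Acid-catalysed ketalisation with azeotropic removal of water masks the methyl ketone as a dioxolane that is inert to the peracid, the Grignard reagent, the borane and the palladium steps ahead.

Step 2
Reactants: 2 2-(but-3-en-1-yl)-2-methyl-1,3-dioxolane
Product: 3 racemic 2-methyl-2-[2-(oxiran-2-yl)ethyl]-1,3-dioxolane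
Conditions: mCPBA, NaHCO3, CH2Cl2, 0 °C to rt
Reagents that add atoms: mCPBA (3-chloroperoxybenzoic acid), OOC(=O)c1cccc(Cl)c1
Why: Prilezhaev epoxidation of the isolated monosubstituted alkene is reliable, and the bicarbonate buffer keeps the acid-labile ketal intact.

Step 3
Reactants: 3 racemic 2-methyl-2-[2-(oxiran-2-yl)ethyl]-1,3-dioxolane
Product: 4 (S)-2-methyl-2-[2-(oxiran-2-yl)ethyl]-1,3-dioxolane
Conditions: (S,S)-(salen)Co(OAc) (trivalent cobalt, 0.5 mol %), H2O (0.55 equiv), THF, 0 °C to rt; distillation from the diol
Reagents that add atoms: none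
Why: Jacobsen hydrolytic kinetic resolution, in which the (S,S) catalyst delivers water to the terminal carbon of the (R)-oxirane much faster than to its enantiomer, should leave (S)-4 in high enantiomeric purity and so fixes the stereocentre that becomes the acetoxy carbon.

Step 4
Reactants: 4 (S)-2-methyl-2-[2-(oxiran-2-yl)ethyl]-1,3-dioxolane; 5 9-bromonon-1-ene
Product: 7 (3R)-1-(2-methyl-1,3-dioxolan-2-yl)tridec-12-en-3-ol, via non-8-en-1-ylmagnesium bromide 6 (not isolated)
Conditions: 5, Mg, THF, rt to 40 °C; then CuI (10 mol %), 4, THF, −40 to 0 °C; sat. aq NH4Cl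
Reagents that add atoms: none
Why: Copper-catalysed SN2 opening of a monosubstituted oxirane by a primary Grignard reagent takes place at the unhindered CH2 terminus, so the C–O stereocentre is carried over untouched (its descriptor changes from S to R only because the former oxirane CH2 drops in CIP rank).

Step 5
Reactants: 7 (3R)-1-(2-methyl-1,3-dioxolan-2-yl)tridec-12-en-3-ol
Product: 8 (3R)-1-(2-methyl-1,3-dioxolan-2-yl)tridec-12-en-3-yl acetate
Conditions: Ac2O, pyridine, DMAP (cat.), CH2Cl2, 0 °C to rt
Reagents that add atoms: acetic anhydride, CC(=O)OC(C)=O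
Why: DMAP-catalysed acylation (nucleophilic catalysis through the N-acetylpyridinium ion) esterifies the secondary alcohol at oxygen without touching the stereocentre, and the basic medium leaves the ketal alone.

Step 6
Reactants: 9 1-bromo-3,5-dimethoxybenzene
Product: 11 2-bromo-4,6-dimethoxybenzaldehyde, via aryl iminium chloride 10 (not isolated)
Conditions: POCl3, DMF, 0 to 90 °C; then ice-water
Reagents that add atoms: N,N-dimethylformamide, CN(C)C=O; water, O
Why: Vilsmeier–Haack formylation, in which the chloroiminium electrophile attacks the ring position para to one methoxy group and ortho to the other (next to bromine) in preference to the more crowded position between the two methoxy groups, and aqueous hydrolysis of the iminium salt frees the aldehyde.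

Step 7
Reactants: 11 2-bromo-4,6-dimethoxybenzaldehyde
Product: 12 2-bromo-4,6-dimethoxybenzoic acid
Conditions: NaClO2, NaH2PO4, 2-methyl-2-butene, t-BuOH/H2O, 0 °C to rt
Reagents that add atoms: sodium chlorite, [Na+].[O-]Cl=O
Why: Pinnick oxidation by chlorous acid converts the aldehyde to the acid under buffered conditions, 2-methyl-2-butene removing the hypochlorous acid that would otherwise chlorinate the electron-rich ring.

Step 8
Reactants: 12 2-bromo-4,6-dimethoxybenzoic acid
Product: 13 methyl 2-bromo-4,6-dimethoxybenzoate
Conditions: MeI, K2CO3, DMF, rt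
Reagents that add atoms: iodomethane, CI
Why: SN2 O-alkylation of the carboxylate avoids the crowded tetrahedral intermediate that makes Fischer esterification of a 2,6-disubstituted benzoic acid slow.

Step 9
Reactants: 8 (3R)-1-(2-methyl-1,3-dioxolan-2-yl)tridec-12-en-3-yl acetate; 13 methyl 2-bromo-4,6-dimethoxybenzoate
Product: 15 methyl 2-[(11R)-11-acetoxy-13-(2-methyl-1,3-dioxolan-2-yl)tridecyl]-4,6-dimethoxybenzoate, via B-alkyl-9-borabicyclo[3.3.1]nonane 14 (not isolated)
Conditions: 8, 9-BBN, THF, 0 °C to rt; then 13, PdCl2(dppf)·CH2Cl2 (5 mol %), aq K3PO4, THF/DMF, 60 °C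
Reagents that add atoms: none
Why: Anti-Markovnikov hydroboration of the terminal alkene by 9-BBN (inert to acetate and ketal at room temperature) is followed by B-alkyl Suzuki–Miyaura coupling, in which zerovalent palladium inserts into the aryl–bromine bond activated by the ortho ester, the base-activated borane transfers its primary alkyl group, and the wide-bite-angle dppf ligand favours reductive elimination over β-hydride elimination.

Step 10
Reactants: 15 methyl 2-[(11R)-11-acetoxy-13-(2-methyl-1,3-dioxolan-2-yl)tridecyl]-4,6-dimethoxybenzoate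
Product: 16 methyl 2-[(11R)-11-acetoxy-14-oxopentadecyl]-4,6-dimethoxybenzoate
Conditions: 1 M aq HCl, THF, 0 °C to rt
Reagents that add atoms: water, O
Why: Acid-catalysed hydrolysis of the dioxolane through its oxocarbenium ion is much faster than hydrolysis of the secondary acetate or of the hindered methyl benzoate, so only the ketone is unveiled.

Step 11
Reactants: 16 methyl 2-[(11R)-11-acetoxy-14-oxopentadecyl]-4,6-dimethoxybenzoate
Product: 18 (3S)-3-[(10R)-10-acetoxy-13-oxotetradecyl]-5,7-dimethoxy-2-benzofuran-1(3H)-one (target CNP0131579.2), via benzylic alcohol 17 (not isolated)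
Conditions: purified cytochrome P450 BM3 (CYP102A1) variant (heme-thiolate iron enzyme, chosen by screening), NADP+ (cat.), D-glucose, glucose dehydrogenase, catalase, air, potassium phosphate buffer pH 7.5, 2% DMSO, 25 °C; then EtOAc extraction and p-TsOH (cat.), CH2Cl2, rt
Reagents that add atoms: dioxygen, O=O
Why: The tetravalent iron-oxo porphyrin radical cation of the enzyme abstracts the pro-S hydrogen of the ring-bound CH2 of 16, and oxygen rebound onto the short-lived benzylic radical from the same face (retention) gives the (S)-benzylic alcohol 17. The hydroxyl of 17 then attacks the neighbouring methyl ester in a 5-exo-trig acyl substitution that expels methanol and closes lactone ring B, which also takes the alcohol out of reach of a second oxidation to the aryl ketone; the acid finish completes any closure held back by the hindered, electron-rich ester. The closest known reaction type is the P450 BM3-variant benzylic hydroxylation of methyl 2-alkylbenzoates with spontaneous lactonisation to 3-alkylphthalides, whose non-enzymatic relative is the carboxyl-directed benzylic C–H lactonisation of 2-alkylbenzoic acids. The new C3 stereocentre is set by the enzyme alone, the variant deciding which diastereotopic hydrogen lies over the iron, since the acetoxy carbon ten bonds away cannot bias it and is not touched. The step needs site selectivity for the benzylic CH2 over O-demethylation of the two aryl ethers and over the chain C–H bonds; the benzylic C–H bonds are the weakest in 16, its long fatty-acid-like chain suits the hydrophobic substrate channel, and the choice of variant places the arene end at the heme. Use of the purified enzyme, free of esterases and ketoreductases, should leave the acetate and the methyl ketone as they are.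

**Compound list**

1 | hex-5-en-2-one | CC(=O)CCC=C | starting material
2 | 2-(but-3-en-1-yl)-2-methyl-1,3-dioxolane | C=CCCC1(C)OCCO1 | intermediate
3 | racemic 2-methyl-2-[2-(oxiran-2-yl)ethyl]-1,3-dioxolane | CC1(CCC2CO2)OCCO1 | intermediate
4 | (S)-2-methyl-2-[2-(oxiran-2-yl)ethyl]-1,3-dioxolane | C1[C@H](CCC2(C)OCCO2)O1 | intermediate
5 | 9-bromonon-1-ene | C=CCCCCCCCBr | starting material
6 | non-8-en-1-ylmagnesium bromide | C=CCCCCCCC[Mg]Br | intermediate
7 | (3R)-1-(2-methyl-1,3-dioxolan-2-yl)tridec-12-en-3-ol | C=CCCCCCCCC[C@H](CCC1(C)OCCO1)O | intermediate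
8 | (3R)-1-(2-methyl-1,3-dioxolan-2-yl)tridec-12-en-3-yl acetate | C=CCCCCCCCC[C@H](CCC1(C)OCCO1)OC(C)=O | intermediate
9 | 1-bromo-3,5-dimethoxybenzene | COc1cc(Br)cc(OC)c1 | starting material
10 | N-[(2-bromo-4,6-dimethoxyphenyl)methylidene]-N-methylmethanaminium chloride | COc1cc(Br)c(C=[N+](C)C)c(OC)c1.[Cl-] | intermediate
11 | 2-bromo-4,6-dimethoxybenzaldehyde | COc1cc(Br)c(C=O)c(OC)c1 | intermediate
12 | 2-bromo-4,6-dimethoxybenzoic acid | COc1cc(Br)c(C(=O)O)c(OC)c1 | intermediate
13 | methyl 2-bromo-4,6-dimethoxybenzoate | COC(=O)c1c(Br)cc(OC)cc1OC | intermediate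
14 | (3R)-13-(9-borabicyclo[3.3.1]nonan-9-yl)-1-(2-methyl-1,3-dioxolan-2-yl)tridecan-3-yl acetate | B1(CCCCCCCCCC[C@H](CCC3(C)OCCO3)OC(C)=O)C2CCCC1CCC2 | intermediate
15 | methyl 2-[(11R)-11-acetoxy-13-(2-methyl-1,3-dioxolan-2-yl)tridecyl]-4,6-dimethoxybenzoate | COC(=O)c1c(CCCCCCCCCC[C@H](CCC2(C)OCCO2)OC(C)=O)cc(OC)cc1OC | intermediate
16 | methyl 2-[(11R)-11-acetoxy-14-oxopentadecyl]-4,6-dimethoxybenzoate | COC(=O)c1c(CCCCCCCCCC[C@H](CCC(C)=O)OC(C)=O)cc(OC)cc1OC | intermediate
17 | methyl 2-[(1S,11R)-11-acetoxy-1-hydroxy-14-oxopentadecyl]-4,6-dimethoxybenzoate | COC(=O)c1c([C@H](CCCCCCCCC[C@H](CCC(C)=O)OC(C)=O)O)cc(OC)cc1OC | intermediate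
18 | (3S)-3-[(10R)-10-acetoxy-13-oxotetradecyl]-5,7-dimethoxy-2-benzofuran-1(3H)-one | COc1cc(OC)c2c(c1)[C@H](CCCCCCCCC[C@H](CCC(C)=O)OC(C)=O)OC2=O | target

**Step count**

Total step count: 11. Longest linear sequence: 8 steps (steps 1 to 5, then 9, 10 and 11).

**Steps most likely to fail**

Step 11. The oxygenation may go to the wrong C–H bond (O-demethylation of either aryl ether, hydroxylation along the chain), may discriminate poorly between the two diastereotopic benzylic hydrogens, or may turn over slowly because the lipophilic substrate binds unproductively and NADPH consumption uncouples. The fallback sets out from 15, where the methyl ketone is still masked, and comes back at 18. Benzylic oxidation with Rh2(cap)4 (dirhodium tetracaprolactamate, cat.), aqueous t-BuOOH and NaHCO3 in 1,2-dichloroethane at 40 °C should give the aryl ketone methyl 2-[(11R)-11-acetoxy-13-(2-methyl-1,3-dioxolan-2-yl)tridecanoyl]-4,6-dimethoxybenzoate F1. Noyori asymmetric transfer hydrogenation with RuCl[(S,S)-TsDPEN](p-cymene) (divalent ruthenium) in HCO2H/Et3N should reduce only this ketone, from the face that gives the (S)-carbinol by analogy with simple aryl alkyl ketones, to the hydroxy ester methyl 2-[(1S,11R)-11-acetoxy-1-hydroxy-13-(2-methyl-1,3-dioxolan-2-yl)tridecyl]-4,6-dimethoxybenzoate F2. F2 should close on its own to the ketal-protected phthalide (3S)-3-[(10R)-10-acetoxy-12-(2-methyl-1,3-dioxolan-2-yl)dodecyl]-5,7-dimethoxy-2-benzofuran-1(3H)-one F3. Treatment with 1 M HCl in THF, as in step 10, then completes the lactonisation, removes the dioxolane and gives 18; C3 is in this case set by the ruthenium catalyst.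

Step 9. Transfer of the alkyl group from boron to the hindered arylpalladium bromide may be slower than protodehalogenation and β-hydride elimination with alkene isomerisation, and the aqueous phosphate may saponify the acetate. The fallback sets out from borane 14 (the hydroboration product of 8) and comes back at 15. Oxidation of 14 with NaBO3·4H2O should give the primary alcohol (3R)-13-hydroxy-1-(2-methyl-1,3-dioxolan-2-yl)tridecan-3-yl acetate F4. Appel-type iodination (I2, PPh3, imidazole, CH2Cl2) should give the iodide (3R)-13-iodo-1-(2-methyl-1,3-dioxolan-2-yl)tridecan-3-yl acetate F5. Zinc insertion (Zn dust, LiCl, THF, 40 °C) should give the alkylzinc iodide [(11R)-11-acetoxy-13-(2-methyl-1,3-dioxolan-2-yl)tridecyl]zinc iodide F6. Negishi coupling of F6 with 13 (Pd(OAc)2, SPhos, THF, rt) under neutral, water-free conditions should then give 15.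

Step 6. Formylation may also take place between the two methoxy groups or twice, the regioisomeric aldehydes must be separated, and the chlorite oxidation that follows can chlorinate the electron-rich ring. The fallback replaces the aryl bromide by an aryl triflate whose substitution pattern is fixed by a bought phenol; it sets out from borane 14 and comes back at 15, so that steps 6 to 8 are not needed. Methyl 2-hydroxy-4,6-dimethoxybenzoate F7 (bought) is converted with Tf2O and pyridine in CH2Cl2 at 0 °C into methyl 2,4-dimethoxy-6-(trifluoromethylsulfonyloxy)benzoate F8. B-alkyl Suzuki coupling of F8 with 14 under the conditions of step 9 (PdCl2(dppf)·CH2Cl2, K3PO4) should give 15.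

**Further compounds**

F1 | step 11 | methyl 2-[(11R)-11-acetoxy-13-(2-methyl-1,3-dioxolan-2-yl)tridecanoyl]-4,6-dimethoxybenzoate | COC(=O)c1c(C(=O)CCCCCCCCC[C@H](CCC2(C)OCCO2)OC(C)=O)cc(OC)cc1OC
F2 | step 11 | methyl 2-[(1S,11R)-11-acetoxy-1-hydroxy-13-(2-methyl-1,3-dioxolan-2-yl)tridecyl]-4,6-dimethoxybenzoate | COC(=O)c1c([C@H](CCCCCCCCC[C@H](CCC2(C)OCCO2)OC(C)=O)O)cc(OC)cc1OC
F3 | step 11 | (3S)-3-[(10R)-10-acetoxy-12-(2-methyl-1,3-dioxolan-2-yl)dodecyl]-5,7-dimethoxy-2-benzofuran-1(3H)-one | COc1cc(OC)c2c(c1)[C@H](CCCCCCCCC[C@H](CCC3(C)OCCO3)OC(C)=O)OC2=O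
F4 | step 9 | (3R)-13-hydroxy-1-(2-methyl-1,3-dioxolan-2-yl)tridecan-3-yl acetate | OCCCCCCCCCC[C@H](CCC1(C)OCCO1)OC(C)=O
F5 | step 9 | (3R)-13-iodo-1-(2-methyl-1,3-dioxolan-2-yl)tridecan-3-yl acetate | ICCCCCCCCCC[C@H](CCC1(C)OCCO1)OC(C)=O
F6 | step 9 | [(11R)-11-acetoxy-13-(2-methyl-1,3-dioxolan-2-yl)tridecyl]zinc iodide | I[Zn]CCCCCCCCCC[C@H](CCC1(C)OCCO1)OC(C)=O
F7 | step 6 | methyl 2-hydroxy-4,6-dimethoxybenzoate | COC(=O)c1c(O)cc(OC)cc1OC
F8 | step 6 | methyl 2,4-dimethoxy-6-(trifluoromethylsulfonyloxy)benzoate | COC(=O)c1c(OS(=O)(=O)C(F)(F)F)cc(OC)cc1OC
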